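Readings and results were computed with made-up constants; scatter was added.

I began with the easy step, reading down the solid column of each earlier run.

| flask | solid substrate | free catalyst | remark | time |
|---|---|---|---|---|
| delta | 1 M | 0.86 mM | run made earlier |  |
| beta | 1 M | 1.8 mM | run made earlier |  |
| eta | 1 M | 3.4 mM | run made earlier |  |
| blue | 1.0 M | 3.6 mM |  | 2.0 min |
| teal | 1.0 M | 1.0 mM |  | 6.0 min |

| run | time / s | target / % | solid substrate / % |
|---|---|---|---|
| delta | 15.0 | 0.9 | 90.8 |
| delta | 30.0 | 0 | 80.6 |
| delta | 50.0 | 2.8 | 69.8 |
| delta | 60.0 | 1.4 | 63.2 |
| delta | 80.0 | 3.2 | 57.0 |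
| beta | 10.0 | 0.6 | 92.3 |
| beta | 20.0 | 2.1 | 87.8 |
| beta | 40.0 | 1.7 | 77.0 |
| beta | 60.0 | 4.9 | 63.6 |
| beta | 80.0 | 7.3 | 55.9 |
| eta | 10.0 | 0.4 | 92.0 |
| eta | 12.0 | 1.6 | 93.7 |
| eta | 25.0 | 2.4 | 83.2 |
| eta | 40.0 | 6.4 | 77.4 |
| eta | 80.0 | 12.8 | 53.2 |

(scatter of a reading: 1 percentage point)

- as a solid, counted per litre of solution: solid substrate
- at the start none of the solid substrate is in solution
- what has only dissolved of solid substrate counts as not reacted

- the winner by amount of target, in percent of the solid substrate charged; "neither" if no more than 2 percentage points parts them (blue / teal / neither)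
- how much target is there at the end, in percent of the solid substrate charged: blue
- how much target is there at the end, in percent of the solid substrate charged: teal

From delta to eta, free catalyst rose from 0.86 mM to 3.4 mM and target at 80.0 s rose from 3.2% to 12.8%, yet the solid substrate stood at 57.0% and 53.2%, with beta at 55.9%. The product followed the catalyst while the loss of its substrate did not. Subtraction cleared this up: in delta, 39.8% of the charge had left the solid without being target, so it sat in solution. Dissolving was one event, and the catalyst worked afterwards on what had dissolved.

The mean loss over these runs gave a feed of 5.58 mM s⁻¹. At that feed the charge lasted 2.99 min, and I carried this run-out time, charge over feed, as the crossing. Before it, I took the dissolved part to grow with time, so target scaled with catalyst and the square of time. After it, the dissolved part drained as a pseudo-first-order decay. Blue's 2.0 min ended earlier than the crossing, and teal's 6.0 min ended later. Scaling from eta, I reckoned 30.5% for blue. For teal I reckoned 18.9% at the crossing and 44.6% at the end, which is more than blue.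

The forecast also chose teal, but with lower figures than mine, 21% for blue and 34% for teal: “Teal's longer time beats blue's higher catalyst.”

The flasks gave 26.6% in blue and 40.2% in teal, and the winner was teal.

    catalyst intermediate → free catalyst + target (k = 4.50 s⁻¹)
    starting material + free catalyst → catalyst intermediate (k = 3.30 L mol⁻¹ s⁻¹)
    2 catalyst intermediate ⇌ resting dimer, settled at all times (K = 270 L mol⁻¹)
    solid substrate ⇌ starting material, rate k4*(cs4 - [starting material]) while solid is left; crystals form when [starting material] > cs4 (solubility = 0.830 M, k = 0.00880 s⁻¹)

The dissolved part was the starting material. Blue, short of its crossing, still held 37.3% as solid at 2.00 min. Teal held 27.1% at 3.00 min, so its feed had fallen below my mean, and 0% at 6.00 min. For a neighbour of blue charged with 0.40 M, charge over feed gave a reckoned run-out time of 1.19 min, earlier than its end at 2.00 min. There the solid stood at 0%, the starting material at 42.8% and the target at 57.1%.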